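**Retrosynthetic overview**
1. Target 29 ⇒ last-stage C3 hydroxylation and C6–O ester bond ⇒ dienone alcohol 13 + silyl-protected dienoic acid 23.
2. 13 ⇒ octalone 10 by γ,δ-dehydrogenation; ring B ⇐ Robinson annulation (imine Michael addition, then aldol condensation) of cyclohexanone 4 with but-3-en-2-one, which also sets the quaternary C4a.
3. 4 ⇒ hydroxy ketone 3 ⇐ meso all-cis diol 2 by a new catalytic enantioselective oxidative desymmetrisation (fixes the absolute configuration of the future C5 and C6); 2 ⇐ all-cis hydrogenation of 2,3-dimethylhydroquinone 1.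
4. 23 ⇐ (S)-2-hydroxy-2-methylbutanoic acid 14 by vinylogous Horner–Wadsworth–Emmons olefination.
5. Ring order: ring A is the reduced benzene ring of 1 and is present from the start; ring B is formed second.

Assumption: compounds 1, 5, 14 and 19 are taken as commercial; ring A carries the ester oxygen and both methyls, ring B is the hydroxy-enone ring, and bicyclic compounds are numbered as naphthalen-2(3H)-ones (C2 carbonyl, C3 carbinol, C4a quaternary, C5 CH(CH3), C6 ester carbon).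

**Route**

Step 1
Reactants: 1 2,3-dimethylbenzene-1,4-diol
Product: 2 (1R,2S,3R,4S)-2,3-dimethylcyclohexane-1,4-diol (all-cis, meso)
Conditions: H2 (50 bar), 5% Rh/Al2O3, i-PrOH, 25 °C; recrystallisation
Reagents that add atoms: none
Why: cis-selective heterogeneous arene hydrogenation delivers all six hydrogens to the ring face lying on the rhodium surface, so both methyls and both hydroxyls come out all-cis (the relative configuration of the future C5 methyl and C6 oxygen), and minor isomers are removed by crystallisation.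

Step 2
Reactants: 2 (1R,2S,3R,4S)-2,3-dimethylcyclohexane-1,4-diol
Product: 3 (2S,3R,4S)-4-hydroxy-2,3-dimethylcyclohexan-1-one
Conditions: 4-benzyl-1-methyl-2-azaadamantane N-oxyl (C17H22NO, single enantiomer, 5 mol%), PhI(OAc)2 (1.1 equiv), CH2Cl2, −20 °C
Reagents that add atoms: none
Why: Proposed new method: enantioselective oxidative desymmetrisation of an unactivated saturated meso-1,4-diol by a chiral oxoammonium ion formed from the nitroxyl and PhI(OAc)2; the two carbinols are enantiotopic, each lying between a CH(CH3) and a CH2 group, so the benzyl-flanked N=O+ pocket accepts the alkoxide and the carbinol hydride of only the (R)-carbinol (C1), which turns the former meso centres into the fixed (3R,4S) stereocentres of 3; the minor enantiomer still carries the fast-reacting carbinol and is drained by a second oxidation to the meso diketone, which raises the ee; the closest known reaction type is chiral-nitroxyl-catalysed oxidative kinetic resolution of secondary alcohols (and oxidative desymmetrisation of benzylic or allylic meso diols); the sense of induction cannot be predicted, so the catalyst antipode that attacks the (R)-carbinol is chosen after a test run.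

Step 3
Reactants: 3 (2S,3R,4S)-4-hydroxy-2,3-dimethylcyclohexan-1-one
Product: 4 (2S,3R,4S)-4-[(tert-butyldimethylsilyl)oxy]-2,3-dimethylcyclohexan-1-one
Conditions: TBSCl, imidazole, DMF, rt
Reagents that add atoms: tert-butyldimethylsilyl chloride, CC(C)(C)[Si](C)(C)Cl
Why: Imidazole-promoted silyl ether formation; the γ-silyloxy group cannot β-eliminate and no fixed stereocentre is touched (C2 may epimerise but is rebuilt in step 4).

Step 4
Reactants: 4 (2S,3R,4S)-4-[(tert-butyldimethylsilyl)oxy]-2,3-dimethylcyclohexan-1-one; 5 but-3-en-2-one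
Product: 8 (2R,3R,4S)-4-[(tert-butyldimethylsilyl)oxy]-2,3-dimethyl-2-(3-oxobutyl)cyclohexan-1-one, via N-benzyl imine 6 (not isolated), via Michael-adduct imine 7 (not isolated)
Conditions: BnNH2, 4 Å MS, PhMe, 60 °C; then 5, THF, 40 °C; then 10% aq AcOH, rt
Reagents that add atoms: water, O (carbonyl oxygen returned on imine hydrolysis); benzylamine, NCc1ccccc1 (its atoms stay only in 6 and 7)
Why: Imine–enamine Michael reaction (first stage of the Robinson annulation): the more substituted secondary enamine tautomer of 6 adds to the enone at C2 on the face anti to the pseudoaxial C3 methyl, which makes C2 quaternary (2R) with the two methyls cis.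

Step 5
Reactants: 8 (2R,3R,4S)-4-[(tert-butyldimethylsilyl)oxy]-2,3-dimethyl-2-(3-oxobutyl)cyclohexan-1-one
Product: 10 (4aR,5R,6S)-6-[(tert-butyldimethylsilyl)oxy]-4a,5-dimethyl-4,4a,5,6,7,8-hexahydronaphthalen-2(3H)-one, via aldol ketol 9 (not isolated)
Conditions: NaOMe (20 mol%), MeOH, 0 to 50 °C
Reagents that add atoms: none
Why: Intramolecular aldol condensation (second stage of the Robinson annulation): the methyl-ketone enolate adds to the ring carbonyl and E1cB dehydration of 9 closes ring B as the conjugated enone without touching the three stereocentres.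

Step 6
Reactants: 10 (4aR,5R,6S)-6-[(tert-butyldimethylsilyl)oxy]-4a,5-dimethyl-4,4a,5,6,7,8-hexahydronaphthalen-2(3H)-one
Product: 11 (4aR,5R,6S)-6-[(tert-butyldimethylsilyl)oxy]-4a,5-dimethyl-2-[(trimethylsilyl)oxy]-3,4,4a,5,6,7-hexahydronaphthalene
Conditions: Me3SiOTf, Et3N, CH2Cl2, 0 °C to rt
Reagents that add atoms: trimethylsilyl trifluoromethanesulfonate, C[Si](C)(C)OS(=O)(=O)C(F)(F)F
Why: Soft enolisation under equilibrating conditions removes the γ-proton at C8 and gives the fully conjugated heteroannular silyl dienol ether needed for the dehydrogenation.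

Step 7
Reactants: 11 (4aR,5R,6S)-6-[(tert-butyldimethylsilyl)oxy]-4a,5-dimethyl-2-[(trimethylsilyl)oxy]-3,4,4a,5,6,7-hexahydronaphthalene
Product: 12 (4aR,5R,6S)-6-[(tert-butyldimethylsilyl)oxy]-4a,5-dimethyl-4,4a,5,6-tetrahydronaphthalen-2(3H)-one
Conditions: Pd(OAc)2 (1.05 equiv), MeCN, rt
Reagents that add atoms: none
Why: Saegusa–Ito oxidation: divalent palladium adds to the dienol ether to give an allyl palladium species whose only β-hydrogens are at C7 (C8a has none), so β-hydride elimination gives the linear 1(8a),7-dienone and zerovalent palladium with no stereocentre touched.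

Step 8
Reactants: 12 (4aR,5R,6S)-6-[(tert-butyldimethylsilyl)oxy]-4a,5-dimethyl-4,4a,5,6-tetrahydronaphthalen-2(3H)-one
Product: 13 (4aR,5R,6S)-6-hydroxy-4a,5-dimethyl-4,4a,5,6-tetrahydronaphthalen-2(3H)-one
Conditions: HF·pyridine, THF, 0 °C to rt
Reagents that add atoms: none
Why: Fluoride-driven desilylation frees the allylic C6 alcohol; the dienone and the stereocentres are inert to buffered HF.

Step 9
Reactants: 14 (S)-2-hydroxy-2-methylbutanoic acid
Product: 15 methyl (S)-2-hydroxy-2-methylbutanoate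
Conditions: MeOH, H2SO4 (cat.), reflux
Reagents that add atoms: methanol, CO
Why: Fischer esterification; the quaternary carbinol centre cannot racemise.

Step 10
Reactants: 15 methyl (S)-2-hydroxy-2-methylbutanoate
Product: 16 methyl (S)-2-methyl-2-[(triethylsilyl)oxy]butanoate
Conditions: Et3SiOTf, 2,6-lutidine, CH2Cl2, 0 °C
Reagents that add atoms: triethylsilyl trifluoromethanesulfonate, CC[Si](CC)(CC)OS(=O)(=O)C(F)(F)F
Why: Silyl triflate with a hindered pyridine base silylates even a tertiary alcohol (silyl ether protection) with the configuration unchanged.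

Step 11
Reactants: 16 methyl (S)-2-methyl-2-[(triethylsilyl)oxy]butanoate
Product: 18 (S)-2-methyl-2-[(triethylsilyl)oxy]butanal, via aluminium hemiacetal 17 (not isolated)
Conditions: i-Bu2AlH, CH2Cl2, −78 °C; aq KNaC4H4O6
Reagents that add atoms: diisobutylaluminium hydride, CC(C)C[AlH]CC(C)C (aluminium and isobutyl groups stay only in 17)
Why: Partial ester reduction: the chelated tetrahedral aluminium hemiacetal 17 survives at −78 °C until aqueous work-up, so the aldehyde forms without over-reduction, and its α-carbon is quaternary and cannot epimerise.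

Step 12
Reactants: 18 (S)-2-methyl-2-[(triethylsilyl)oxy]butanal; 19 ethyl (E)-4-(diethoxyphosphoryl)but-2-enoate
Product: 21 ethyl (2E,4E,6S)-6-methyl-6-[(triethylsilyl)oxy]octa-2,4-dienoate, via lithiated phosphonate 20 (not isolated)
Conditions: 19, LiN(SiMe3)2, THF, −78 °C; then 18, −78 to 0 °C
Reagents that add atoms: lithium bis(trimethylsilyl)amide, [Li+].C[Si](C)(C)[N-][Si](C)(C)C (lithium stays only in 20)
Why: Vinylogous Horner–Wadsworth–Emmons olefination: the stabilised anion 20 adds through the carbon next to phosphorus and elimination of phosphate gives the new C4=C5 bond with E geometry, while the C2=C3 bond stays E.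

Step 13
Reactants: 21 ethyl (2E,4E,6S)-6-methyl-6-[(triethylsilyl)oxy]octa-2,4-dienoate
Product: 23 (2E,4E,6S)-6-methyl-6-[(triethylsilyl)oxy]octa-2,4-dienoic acid, via lithium carboxylate 22 (not isolated)
Conditions: LiOH, THF/MeOH/H2O, rt; then 1 M HCl to pH 4
Reagents that add atoms: lithium hydroxide, [Li+].[OH-] (oxygen of the acid OH; lithium stays only in 22)
Why: Saponification by acyl–oxygen cleavage followed by mild acidification; the tertiary triethylsilyl ether and the diene survive LiOH at room temperature.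

Step 14
Reactants: 23 (2E,4E,6S)-6-methyl-6-[(triethylsilyl)oxy]octa-2,4-dienoic acid; 13 (4aR,5R,6S)-6-hydroxy-4a,5-dimethyl-4,4a,5,6-tetrahydronaphthalen-2(3H)-one
Product: 25 (4aR,5R,6S)-4a,5-dimethyl-2-oxo-2,3,4,4a,5,6-hexahydronaphthalen-6-yl (2E,4E,6S)-6-methyl-6-[(triethylsilyl)oxy]octa-2,4-dienoate, via mixed anhydride 24 (not isolated)
Conditions: 23, 2,4,6-Cl3C6H2COCl, Et3N, THF, rt; then 13, DMAP, PhMe, 40 °C
Reagents that add atoms: 2,4,6-trichlorobenzoyl chloride, O=C(Cl)c1c(Cl)cc(Cl)cc1Cl (its aroyl group stays only in 24)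
Why: Yamaguchi esterification: DMAP attacks the less hindered dienoyl carbonyl of 24 and the acylpyridinium acylates the hindered allylic alcohol with retention at C6 (its C–O bond is not broken), and the acid has no γ-hydrogen that could deconjugate.

Step 15
Reactants: 25 (4aR,5R,6S)-4a,5-dimethyl-2-oxo-2,3,4,4a,5,6-hexahydronaphthalen-6-yl (2E,4E,6S)-6-methyl-6-[(triethylsilyl)oxy]octa-2,4-dienoate
Product: 28 (3R,4aR,5R,6S)-3-hydroxy-4a,5-dimethyl-2-oxo-2,3,4,4a,5,6-hexahydronaphthalen-6-yl (2E,4E,6S)-6-methyl-6-[(triethylsilyl)oxy]octa-2,4-dienoate, via potassium enolate 26 (not isolated), via potassium alkoxide 27 (not isolated)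
Conditions: KN(SiMe3)2, THF, −78 °C; then 2-(phenylsulfonyl)-3-phenyloxaziridine, −78 °C; AcOH
Reagents that add atoms: 2-(phenylsulfonyl)-3-phenyloxaziridine, O=S(=O)(c1ccccc1)N1OC1c1ccccc1; potassium bis(trimethylsilyl)amide, [K+].C[Si](C)(C)[N-][Si](C)(C)C (potassium stays only in 26 and 27)
Why: Kinetic α′-deprotonation at C3 by the hindered amide gives the cross-conjugated enolate 26, and Davis oxaziridine hydroxylation (electrophilic oxygen transfer) occurs on the face anti to the axial C4a methyl to give the equatorial (3R)-alcohol, which is also the more stable epimer; the dienoate has no acidic hydrogen.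

Step 16
Reactants: 28 (3R,4aR,5R,6S)-3-hydroxy-4a,5-dimethyl-2-oxo-2,3,4,4a,5,6-hexahydronaphthalen-6-yl (2E,4E,6S)-6-methyl-6-[(triethylsilyl)oxy]octa-2,4-dienoate
Product: 29 (3R,4aR,5R,6S)-3-hydroxy-4a,5-dimethyl-2-oxo-2,3,4,4a,5,6-hexahydronaphthalen-6-yl (2E,4E,6S)-6-hydroxy-6-methylocta-2,4-dienoate
Conditions: HF·pyridine, pyridine, THF, 0 °C to rt
Reagents that add atoms: none
Why: Fluoride-driven cleavage of the tertiary triethylsilyl ether (desilylation) under buffered conditions that leave the allylic ester, the α-ketol and the dienone intact, giving the target.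

**Compound list**
1 | 2,3-dimethylbenzene-1,4-diol | Cc1c(O)ccc(O)c1C | starting material
2 | (1R,2S,3R,4S)-2,3-dimethylcyclohexane-1,4-diol (all-cis, meso) | O[C@H]1CC[C@@H](O)[C@@H](C)[C@H]1C | intermediate
3 | (2S,3R,4S)-4-hydroxy-2,3-dimethylcyclohexan-1-one | O[C@H]1CCC(=O)[C@@H](C)[C@H]1C | intermediate
4 | (2S,3R,4S)-4-[(tert-butyldimethylsilyl)oxy]-2,3-dimethylcyclohexan-1-one | CC(C)(C)[Si](C)(C)O[C@H]1CCC(=O)[C@@H](C)[C@H]1C | intermediate
5 | but-3-en-2-one | C=CC(C)=O | starting material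
6 | (2S,3R,4S)-N-benzyl-4-[(tert-butyldimethylsilyl)oxy]-2,3-dimethylcyclohexan-1-imine | CC(C)(C)[Si](C)(C)O[C@H]1CCC(=NCc2ccccc2)[C@@H](C)[C@H]1C | intermediate (not isolated)
7 | 4-[(1R,5S,6R)-2-(benzylimino)-5-[(tert-butyldimethylsilyl)oxy]-1,6-dimethylcyclohexyl]butan-2-one | CC(=O)CC[C@]1(C)[C@@H](C)[C@@H](O[Si](C)(C)C(C)(C)C)CCC1=NCc1ccccc1 | intermediate (not isolated)
8 | (2R,3R,4S)-4-[(tert-butyldimethylsilyl)oxy]-2,3-dimethyl-2-(3-oxobutyl)cyclohexan-1-one | CC(=O)CC[C@]1(C)[C@@H](C)[C@@H](O[Si](C)(C)C(C)(C)C)CCC1=O | intermediate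
9 | (4aR,5R,6S)-6-[(tert-butyldimethylsilyl)oxy]-8a-hydroxy-4a,5-dimethyloctahydronaphthalen-2(1H)-one (C8a not defined) | CC(C)(C)[Si](C)(C)O[C@H]1CCC2(O)CC(=O)CC[C@]2(C)[C@H]1C | intermediate (not isolated)
10 | (4aR,5R,6S)-6-[(tert-butyldimethylsilyl)oxy]-4a,5-dimethyl-4,4a,5,6,7,8-hexahydronaphthalen-2(3H)-one | CC(C)(C)[Si](C)(C)O[C@H]1CCC2=CC(=O)CC[C@]2(C)[C@H]1C | intermediate
11 | (4aR,5R,6S)-6-[(tert-butyldimethylsilyl)oxy]-4a,5-dimethyl-2-[(trimethylsilyl)oxy]-3,4,4a,5,6,7-hexahydronaphthalene | CC(C)(C)[Si](C)(C)O[C@H]1CC=C2C=C(O[Si](C)(C)C)CC[C@]2(C)[C@H]1C | intermediate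
12 | (4aR,5R,6S)-6-[(tert-butyldimethylsilyl)oxy]-4a,5-dimethyl-4,4a,5,6-tetrahydronaphthalen-2(3H)-one | CC(C)(C)[Si](C)(C)O[C@H]1C=CC2=CC(=O)CC[C@]2(C)[C@H]1C | intermediate
13 | (4aR,5R,6S)-6-hydroxy-4a,5-dimethyl-4,4a,5,6-tetrahydronaphthalen-2(3H)-one | O[C@H]1C=CC2=CC(=O)CC[C@]2(C)[C@H]1C | intermediate
14 | (S)-2-hydroxy-2-methylbutanoic acid | CC[C@](C)(O)C(=O)O | starting material
15 | methyl (S)-2-hydroxy-2-methylbutanoate | CC[C@](C)(O)C(=O)OC | intermediate
16 | methyl (S)-2-methyl-2-[(triethylsilyl)oxy]butanoate | CC[C@](C)(O[Si](CC)(CC)CC)C(=O)OC | intermediate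
17 | [(2S)-1-methoxy-2-methyl-2-[(triethylsilyl)oxy]butoxy]bis(2-methylpropyl)aluminium (C1 not defined) | CC[C@](C)(O[Si](CC)(CC)CC)C(OC)O[Al](CC(C)C)CC(C)C | intermediate (not isolated)
18 | (S)-2-methyl-2-[(triethylsilyl)oxy]butanal | CC[C@](C)(O[Si](CC)(CC)CC)C=O | intermediate
19 | ethyl (E)-4-(diethoxyphosphoryl)but-2-enoate | CCOC(=O)/C=C/CP(=O)(OCC)OCC | starting material
20 | lithium salt of 19 (carbanion at C4) | [Li+].CCOC(=O)/C=C/[CH-]P(=O)(OCC)OCC | intermediate (not isolated)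
21 | ethyl (2E,4E,6S)-6-methyl-6-[(triethylsilyl)oxy]octa-2,4-dienoate | CC[C@](C)(O[Si](CC)(CC)CC)/C=C/C=C/C(=O)OCC | intermediate
22 | lithium (2E,4E,6S)-6-methyl-6-[(triethylsilyl)oxy]octa-2,4-dienoate | [Li+].CC[C@](C)(O[Si](CC)(CC)CC)/C=C/C=C/C(=O)[O-] | intermediate (not isolated)
23 | (2E,4E,6S)-6-methyl-6-[(triethylsilyl)oxy]octa-2,4-dienoic acid | CC[C@](C)(O[Si](CC)(CC)CC)/C=C/C=C/C(=O)O | intermediate
24 | (2E,4E,6S)-6-methyl-6-[(triethylsilyl)oxy]octa-2,4-dienoic 2,4,6-trichlorobenzoic anhydride | CC[C@](C)(O[Si](CC)(CC)CC)/C=C/C=C/C(=O)OC(=O)c1c(Cl)cc(Cl)cc1Cl | intermediate (not isolated)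
25 | (4aR,5R,6S)-4a,5-dimethyl-2-oxo-2,3,4,4a,5,6-hexahydronaphthalen-6-yl (2E,4E,6S)-6-methyl-6-[(triethylsilyl)oxy]octa-2,4-dienoate | CC[C@](C)(O[Si](CC)(CC)CC)/C=C/C=C/C(=O)O[C@H]1C=CC2=CC(=O)CC[C@]2(C)[C@H]1C | intermediate
26 | potassium C2 enolate of 25 (C2=C3) | [K+].CC[C@](C)(O[Si](CC)(CC)CC)/C=C/C=C/C(=O)O[C@H]1C=CC2=CC([O-])=CC[C@]2(C)[C@H]1C | intermediate (not isolated)
27 | potassium C3 alkoxide of 28 | [K+].CC[C@](C)(O[Si](CC)(CC)CC)/C=C/C=C/C(=O)O[C@H]1C=CC2=CC(=O)[C@H]([O-])C[C@]2(C)[C@H]1C | intermediate (not isolated)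
28 | (3R,4aR,5R,6S)-3-hydroxy-4a,5-dimethyl-2-oxo-2,3,4,4a,5,6-hexahydronaphthalen-6-yl (2E,4E,6S)-6-methyl-6-[(triethylsilyl)oxy]octa-2,4-dienoate | CC[C@](C)(O[Si](CC)(CC)CC)/C=C/C=C/C(=O)O[C@H]1C=CC2=CC(=O)[C@H](O)C[C@]2(C)[C@H]1C | intermediate
29 | (3R,4aR,5R,6S)-3-hydroxy-4a,5-dimethyl-2-oxo-2,3,4,4a,5,6-hexahydronaphthalen-6-yl (2E,4E,6S)-6-hydroxy-6-methylocta-2,4-dienoate (CNP0260852.4) | CC[C@](C)(O)/C=C/C=C/C(=O)O[C@H]1C=CC2=CC(=O)[C@H](O)C[C@]2(C)[C@H]1C | target

**Step count and risks**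
Total: 16 steps. Longest linear sequence: 11 steps (steps 1–8 and 14–16, from 1); the side chain takes 5 steps (9–13).

Steps most likely to fail:

Step 2 (the new desymmetrisation; risk: low ee or over-oxidation to the diketone). The fallback uses known chemistry, sets out from 2 and comes back at 4. Lipase-catalysed desymmetrising monoacetylation of 2 (lipase from Burkholderia cepacia, vinyl acetate, t-BuOMe, 30 °C) should acylate the (R)-carbinol, as the Kazlauskas rule predicts for a carbinol whose larger flank is CH(CH3), and give (1R,2S,3R,4S)-4-hydroxy-2,3-dimethylcyclohexyl acetate F1. Silylation (TBSCl, imidazole, DMF) gives (1R,2S,3R,4S)-4-[(tert-butyldimethylsilyl)oxy]-2,3-dimethylcyclohexyl acetate F2. Methanolysis (K2CO3, MeOH) gives (1R,2S,3R,4S)-4-[(tert-butyldimethylsilyl)oxy]-2,3-dimethylcyclohexan-1-ol F3, and Dess–Martin oxidation of F3 gives 4.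

Step 7 (risk: some cross-conjugated silyl enol ether from step 6 would be dehydrogenated to the 1(8a),3-dienone, and palladium turnover may be poor on the hindered diene). The fallback sets out from 11 and comes back at 12 by halogenation–elimination instead of palladium chemistry. γ-Bromination of the dienol ether with NBS (THF, −78 °C) gives (4aR,5R,6S)-8-bromo-6-[(tert-butyldimethylsilyl)oxy]-4a,5-dimethyl-4,4a,5,6,7,8-hexahydronaphthalen-2(3H)-one F4 as C8 epimers, and dehydrobromination (Li2CO3, LiBr, DMF, 110 °C) gives 12.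

Step 15 (risk: late enolate oxidation in the presence of the allylic dienoate). The fallback sets out from 12 and comes back at 29 by hydroxylating before the ester is attached. KN(SiMe3)2 then 2-(phenylsulfonyl)-3-phenyloxaziridine on 12 gives (3R,4aR,5R,6S)-6-[(tert-butyldimethylsilyl)oxy]-3-hydroxy-4a,5-dimethyl-4,4a,5,6-tetrahydronaphthalen-2(3H)-one F5. TBDPSCl and imidazole in DMF give (3R,4aR,5R,6S)-6-[(tert-butyldimethylsilyl)oxy]-3-[(tert-butyldiphenylsilyl)oxy]-4a,5-dimethyl-4,4a,5,6-tetrahydronaphthalen-2(3H)-one F6. Selective removal of the tert-butyldimethylsilyl group (HF·pyridine with extra pyridine, THF, 0 °C) gives (3R,4aR,5R,6S)-3-[(tert-butyldiphenylsilyl)oxy]-6-hydroxy-4a,5-dimethyl-4,4a,5,6-tetrahydronaphthalen-2(3H)-one F7. Yamaguchi esterification of F7 with 23 (through 24) gives (3R,4aR,5R,6S)-3-[(tert-butyldiphenylsilyl)oxy]-4a,5-dimethyl-2-oxo-2,3,4,4a,5,6-hexahydronaphthalen-6-yl (2E,4E,6S)-6-methyl-6-[(triethylsilyl)oxy]octa-2,4-dienoate F8, and excess HF·pyridine at rt removes both remaining silyl groups to give 29.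

**Further compounds**
F1 | step 2 | (1R,2S,3R,4S)-4-hydroxy-2,3-dimethylcyclohexyl acetate | O[C@H]1CC[C@@H](OC(C)=O)[C@@H](C)[C@H]1C
F2 | step 2 | (1R,2S,3R,4S)-4-[(tert-butyldimethylsilyl)oxy]-2,3-dimethylcyclohexyl acetate | CC(C)(C)[Si](C)(C)O[C@H]1CC[C@@H](OC(C)=O)[C@@H](C)[C@H]1C
F3 | step 2 | (1R,2S,3R,4S)-4-[(tert-butyldimethylsilyl)oxy]-2,3-dimethylcyclohexan-1-ol | CC(C)(C)[Si](C)(C)O[C@H]1CC[C@@H](O)[C@@H](C)[C@H]1C
F4 | step 7 | (4aR,5R,6S)-8-bromo-6-[(tert-butyldimethylsilyl)oxy]-4a,5-dimethyl-4,4a,5,6,7,8-hexahydronaphthalen-2(3H)-one (C8 epimers) | CC(C)(C)[Si](C)(C)O[C@H]1CC(Br)C2=CC(=O)CC[C@]2(C)[C@H]1C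
F5 | step 15 | (3R,4aR,5R,6S)-6-[(tert-butyldimethylsilyl)oxy]-3-hydroxy-4a,5-dimethyl-4,4a,5,6-tetrahydronaphthalen-2(3H)-one | CC(C)(C)[Si](C)(C)O[C@H]1C=CC2=CC(=O)[C@H](O)C[C@]2(C)[C@H]1C
F6 | step 15 | (3R,4aR,5R,6S)-6-[(tert-butyldimethylsilyl)oxy]-3-[(tert-butyldiphenylsilyl)oxy]-4a,5-dimethyl-4,4a,5,6-tetrahydronaphthalen-2(3H)-one | CC(C)(C)[Si](C)(C)O[C@H]1C=CC2=CC(=O)[C@H](O[Si](c3ccccc3)(c3ccccc3)C(C)(C)C)C[C@]2(C)[C@H]1C
F7 | step 15 | (3R,4aR,5R,6S)-3-[(tert-butyldiphenylsilyl)oxy]-6-hydroxy-4a,5-dimethyl-4,4a,5,6-tetrahydronaphthalen-2(3H)-one | O[C@H]1C=CC2=CC(=O)[C@H](O[Si](c3ccccc3)(c3ccccc3)C(C)(C)C)C[C@]2(C)[C@H]1C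
F8 | step 15 | (3R,4aR,5R,6S)-3-[(tert-butyldiphenylsilyl)oxy]-4a,5-dimethyl-2-oxo-2,3,4,4a,5,6-hexahydronaphthalen-6-yl (2E,4E,6S)-6-methyl-6-[(triethylsilyl)oxy]octa-2,4-dienoate | CC[C@](C)(O[Si](CC)(CC)CC)/C=C/C=C/C(=O)O[C@H]1C=CC2=CC(=O)[C@H](O[Si](c3ccccc3)(c3ccccc3)C(C)(C)C)C[C@]2(C)[C@H]1C
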